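**Retrosynthetic overview**
- The target (ring A–O–ring B–O–ring C–ring D) is reached by tenfold O-dealkylation of its per-alkyl ether. That ether is cut at the ring B–O–ring C bond, an Ullmann union of a ring C phenol with the aryl bromide of fragment A–O–B, itself from an iodide-selective Ullmann coupling.
- The strategy rests on ring C: oxygens at C1 and C4 (a para pair), further oxygens at C2 and C6, hydrogen at C3 and ring D at C5. This is the pattern that ring expansion of a squarate-derived 4-(1-alkoxy-2-arylethenyl)-3-alkoxy-4-oxycyclobutenone delivers. Cyclobutenone C1, C2, C3, C4 become ring C C4, C3, C2, C1; the vinyl carbons become C6 and C5; the new bond is C4–C5.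
- The cyclobutenone comes from 3-isopropoxycyclobutenedione (from diisopropyl squarate) and a (Z)-α-ethoxy-β-arylvinyllithium. This is made by tin–lithium exchange of a stannane from syn-hydrostannation of an aryl ynol ether, not by deprotonation, since alkyllithiums would metalate the 3- and 5-positions of the trimethoxyphenyl ring.
- The carbinol oxygen is silylated before thermolysis, so the ring expansion leaves only O4 of ring C free. O4 is methylated and O1 is then unmasked for the diaryl ether coupling.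
- Rings A, B and D are bought as arenes; ring C is the only ring formed (step 6).

Key step: step 6

Assumption: 2-iodo-1,3,5-trimethoxybenzene, ethoxyacetylene (solution in hexanes), 2,4,6-trimethoxyphenol and 1-bromo-3-iodo-5-methoxybenzene are treated as purchasable. The enol ether carries ethyl because ethoxyacetylene is the available ynol ether, and every O-alkyl group falls in the last step.

**Route**

Step 1
Reactants: 1 2-iodo-1,3,5-trimethoxybenzene; 2 ethoxyacetylene
Product: 5 2-(ethoxyethynyl)-1,3,5-trimethoxybenzene, via lithium ethoxyacetylide 3 (not isolated), via (ethoxyethynyl)zinc chloride 4 (not isolated)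
Conditions: 2 (1.5 equiv), n-BuLi, THF, −78 °C; ZnCl2, −78 → 0 °C; then 1, Pd(PPh3)4 (5 mol %), rt → 50 °C; neutral alumina
Reagents that add atoms: none
Why: Negishi coupling of an alkynylzinc with an aryl iodide, in which the zinc acetylide should transmetalate to the hindered, electron-rich arylpalladium iodide well below the temperature at which an ethyl ynol ether fragments, with no ammonium salt or water present to hydrate the product.

Step 2
Reactants: 5 2-(ethoxyethynyl)-1,3,5-trimethoxybenzene
Product: 6 (E)-tributyl[1-ethoxy-2-(2,4,6-trimethoxyphenyl)ethenyl]stannane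
Conditions: Bu3SnH (1.1 equiv), Pd(PPh3)4 (3 mol %), THF, 0 °C → rt; Et3N-deactivated silica
Reagents that add atoms: tributyltin hydride, CCCC[SnH](CCCC)CCCC
Why: Palladium-catalysed syn-hydrostannation of a 1-alkoxyalkyne, in which the polarisation of the ynol ether should send tin to the oxygen-bearing carbon and hydrogen to the aryl-bearing carbon, and the cis addition places aryl and ethoxy on the same side of the double bond.

Step 3
Reactants: 7 diisopropyl squarate
Product: 9 3-isopropoxycyclobut-3-ene-1,2-dione, via 4-hydroxy-2,3-diisopropoxycyclobut-2-en-1-one 8 (not isolated)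
Conditions: LiAlH(OtBu)3 (1.05 equiv), THF, −78 → −20 °C; aqueous work-up; crude 8, conc. HCl (cat.), CH2Cl2, rt
Reagents that add atoms: water, O
Why: Mono-1,2-reduction of one of the two equivalent carbonyls by the bulky hydride, then acid-mediated loss of the allylic hydroxyl and hydrolysis of the alkoxy-stabilised cation with loss of isopropanol, the standard transposition of squarate adducts to 3-alkoxycyclobutenediones.

Step 4
Reactants: 6 (E)-tributyl[1-ethoxy-2-(2,4,6-trimethoxyphenyl)ethenyl]stannane; 9 3-isopropoxycyclobut-3-ene-1,2-dione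
Product: 11 4-[(Z)-1-ethoxy-2-(2,4,6-trimethoxyphenyl)ethenyl]-4-hydroxy-3-isopropoxycyclobut-2-en-1-one (racemic), via (Z)-1-ethoxy-2-(2,4,6-trimethoxyphenyl)ethenyllithium 10 (not isolated)
Conditions: 6, n-BuLi (1.0 equiv), THF, −78 °C, 30 min; cannulate into 9 (1.2 equiv), THF, −78 °C; sat. aq NH4Cl at −78 °C; Et3N-deactivated silica
Reagents that add atoms: none
Why: Tin–lithium exchange is fast at −78 °C and retains the alkene geometry, so it should outpace metalation of the trimethoxyphenyl ring, and the vinyllithium should add 1,2 to the ketone-like carbonyl of 9 (the one not in vinylogous-ester conjugation with the isopropoxy group) to give the tertiary carbinol.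

Step 5
Reactants: 11 4-[(Z)-1-ethoxy-2-(2,4,6-trimethoxyphenyl)ethenyl]-4-hydroxy-3-isopropoxycyclobut-2-en-1-one
Product: 12 4-[(tert-butyldimethylsilyl)oxy]-4-[(Z)-1-ethoxy-2-(2,4,6-trimethoxyphenyl)ethenyl]-3-isopropoxycyclobut-2-en-1-one (racemic)
Conditions: TBSOTf (1.5 equiv), 2,6-lutidine (3 equiv), CH2Cl2, −78 → 0 °C
Reagents that add atoms: tert-butyldimethylsilyl trifluoromethanesulfonate, CC(C)(C)[Si](C)(C)OS(=O)(=O)C(F)(F)F
Why: Silyl triflate silylation of a tertiary alcohol under lutidine buffering, which should spare the acid-labile enol ether and vinylogous ester and marks the oxygen that becomes O1 of ring C.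

Step 6
Reactants: 12 4-[(tert-butyldimethylsilyl)oxy]-4-[(Z)-1-ethoxy-2-(2,4,6-trimethoxyphenyl)ethenyl]-3-isopropoxycyclobut-2-en-1-one
Product: 15 4-[(tert-butyldimethylsilyl)oxy]-3-ethoxy-5-isopropoxy-2-(2,4,6-trimethoxyphenyl)phenol, via dienylketene 13 (not isolated), via cyclohexa-2,4-dienone 14 (not isolated)
Conditions: degassed toluene (0.02 M), 110 °C, argon
Reagents that add atoms: none
Why: Heating should open the cyclobutenone by conrotatory 4π cleavage of the C1–C4 bond to dienylketene 13, which closes by 6π electrocyclization between the ketene carbon and the aryl-bearing vinyl carbon (the C4–C5 bond of ring C) to dienone 14, and a proton shift from the new sp3 carbon to the carbonyl oxygen then aromatises it to phenol 15. The closest known reaction is the Moore rearrangement of 4-alkenyl-4-alkoxy- and 4-siloxycyclobutenones to hydroquinone monoethers. Ring C is closed as an all-carbon six-membered ring by a thermally allowed disrotatory 6π electrocyclization of the ketene-containing triene. No stereocentre remains, since that of 12 is lost on ring opening and that of 14 on tautomerisation. The step needs torquoselectivity (silyloxy outward, alkenyl inward, so that the alkenyl group and not the oxygen faces the ketene), which the donor oxygen substituent secures, and an open approach at the vinyl terminus, which the Z enol ether secures by turning hydrogen and not the aryl group inward. The silyl group stays on O1, so the product should carry a single free phenol at O4.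

Step 7
Reactants: 15 4-[(tert-butyldimethylsilyl)oxy]-3-ethoxy-5-isopropoxy-2-(2,4,6-trimethoxyphenyl)phenol
Product: 16 tert-butyl[2-ethoxy-6-isopropoxy-4-methoxy-3-(2,4,6-trimethoxyphenyl)phenoxy]dimethylsilane
Conditions: MeI (3 equiv), K2CO3 (2 equiv), dry acetone, rt → 40 °C, argon
Reagents that add atoms: iodomethane, CI
Why: Williamson O-methylation of the only free phenol, with the silyl ether on the doubly ortho-alkoxylated oxygen expected to survive carbonate in dry acetone.

Step 8
Reactants: 16 tert-butyl[2-ethoxy-6-isopropoxy-4-methoxy-3-(2,4,6-trimethoxyphenyl)phenoxy]dimethylsilane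
Product: 17 2-ethoxy-6-isopropoxy-4-methoxy-3-(2,4,6-trimethoxyphenyl)phenol
Conditions: TBAF (1.2 equiv), AcOH (1.2 equiv), THF, 0 °C, argon
Reagents that add atoms: none
Why: Fluoride cleavage of an aryl silyl ether, buffered with acetic acid so that the electron-rich phenol is not left as the oxidation-prone free phenoxide.

Step 9
Reactants: 18 2,4,6-trimethoxyphenol; 19 1-bromo-3-iodo-5-methoxybenzene
Product: 20 1-bromo-3-methoxy-5-(2,4,6-trimethoxyphenoxy)benzene
Conditions: 19 (1.3 equiv), CuI (10 mol %), picolinic acid (20 mol %), K3PO4 (2 equiv), DMSO, 80 °C, argon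
Reagents that add atoms: none
Why: Ullmann-type C–O coupling with a copper–picolinate catalyst that tolerates 2,6-disubstituted phenols, in which the C–I bond should react with monovalent copper much faster than the C–Br bond, so the bromide is kept for step 10.

Step 10
Reactants: 17 2-ethoxy-6-isopropoxy-4-methoxy-3-(2,4,6-trimethoxyphenyl)phenol; 20 1-bromo-3-methoxy-5-(2,4,6-trimethoxyphenoxy)benzene
Product: 21 1-[2-ethoxy-6-isopropoxy-4-methoxy-3-(2,4,6-trimethoxyphenyl)phenoxy]-3-methoxy-5-(2,4,6-trimethoxyphenoxy)benzene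
Conditions: CuI (20 mol %), picolinic acid (40 mol %), K3PO4 (2 equiv), DMSO, 110 °C, argon
Reagents that add atoms: none
Why: Ullmann diaryl ether synthesis at an aryl bromide whose two ortho positions are free, so that the steric demand lies on the phenol alone, with a ligand system suited to 2,6-disubstituted phenols.

Step 11
Reactants: 21 1-[2-ethoxy-6-isopropoxy-4-methoxy-3-(2,4,6-trimethoxyphenyl)phenoxy]-3-methoxy-5-(2,4,6-trimethoxyphenoxy)benzene
Product: 22 3-[3-hydroxy-5-(2,4,6-trihydroxyphenoxy)phenoxy]biphenyl-2,2',4,4',6,6'-hexol (CNP0260439.0)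
Conditions: BBr3 (20 equiv), CH2Cl2, −78 °C → rt; MeOH then H2O, 0 °C; argon; reversed-phase chromatography
Reagents that add atoms: none
Why: Lewis-acid dealkylation of alkyl aryl ethers, in which bromide attacks the O-alkyl carbon of each boron-complexed ether, should remove the eight methyl, one ethyl and one isopropyl groups while the diaryl ether and biaryl bonds resist.

**Compound list**
1 | 2-iodo-1,3,5-trimethoxybenzene | COc1cc(OC)c(I)c(OC)c1 | starting material
2 | ethoxyacetylene | CCOC#C | starting material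
3 | lithium ethoxyacetylide | CCOC#C[Li] | intermediate
4 | (ethoxyethynyl)zinc chloride | CCOC#C[Zn]Cl | intermediate
5 | 2-(ethoxyethynyl)-1,3,5-trimethoxybenzene | CCOC#Cc1c(OC)cc(OC)cc1OC | intermediate
6 | (E)-tributyl[1-ethoxy-2-(2,4,6-trimethoxyphenyl)ethenyl]stannane | CCO/C([Sn](CCCC)(CCCC)CCCC)=C\c1c(OC)cc(OC)cc1OC | intermediate
7 | diisopropyl squarate (3,4-diisopropoxycyclobut-3-ene-1,2-dione) | CC(C)OC1=C(OC(C)C)C(=O)C1=O | starting material
8 | 4-hydroxy-2,3-diisopropoxycyclobut-2-en-1-one (racemic) | CC(C)OC1=C(OC(C)C)C(O)C1=O | intermediate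
9 | 3-isopropoxycyclobut-3-ene-1,2-dione | CC(C)OC1=CC(=O)C1=O | intermediate
10 | (Z)-1-ethoxy-2-(2,4,6-trimethoxyphenyl)ethenyllithium | CCO/C([Li])=C\c1c(OC)cc(OC)cc1OC | intermediate
11 | 4-[(Z)-1-ethoxy-2-(2,4,6-trimethoxyphenyl)ethenyl]-4-hydroxy-3-isopropoxycyclobut-2-en-1-one (racemic) | CC(C)OC1=CC(=O)C1(O)/C(OCC)=C/c1c(OC)cc(OC)cc1OC | intermediate
12 | 4-[(tert-butyldimethylsilyl)oxy]-4-[(Z)-1-ethoxy-2-(2,4,6-trimethoxyphenyl)ethenyl]-3-isopropoxycyclobut-2-en-1-one (racemic) | CC(C)OC1=CC(=O)C1(O[Si](C)(C)C(C)(C)C)/C(OCC)=C/c1c(OC)cc(OC)cc1OC | intermediate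
13 | (3Z,5Z)-4-[(tert-butyldimethylsilyl)oxy]-5-ethoxy-3-isopropoxy-6-(2,4,6-trimethoxyphenyl)hexa-1,3,5-trien-1-one (dienylketene) | O=C=C/C(OC(C)C)=C(O[Si](C)(C)C(C)(C)C)\C(OCC)=C\c1c(OC)cc(OC)cc1OC | intermediate
14 | 4-[(tert-butyldimethylsilyl)oxy]-5-ethoxy-3-isopropoxy-6-(2,4,6-trimethoxyphenyl)cyclohexa-2,4-dien-1-one (racemic) | O=C1C=C(OC(C)C)C(O[Si](C)(C)C(C)(C)C)=C(OCC)C1c1c(OC)cc(OC)cc1OC | intermediate
15 | 4-[(tert-butyldimethylsilyl)oxy]-3-ethoxy-5-isopropoxy-2-(2,4,6-trimethoxyphenyl)phenol | CC(C)Oc1cc(O)c(-c2c(OC)cc(OC)cc2OC)c(OCC)c1O[Si](C)(C)C(C)(C)C | intermediate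
16 | tert-butyl[2-ethoxy-6-isopropoxy-4-methoxy-3-(2,4,6-trimethoxyphenyl)phenoxy]dimethylsilane | CC(C)Oc1cc(OC)c(-c2c(OC)cc(OC)cc2OC)c(OCC)c1O[Si](C)(C)C(C)(C)C | intermediate
17 | 2-ethoxy-6-isopropoxy-4-methoxy-3-(2,4,6-trimethoxyphenyl)phenol | CC(C)Oc1cc(OC)c(-c2c(OC)cc(OC)cc2OC)c(OCC)c1O | intermediate
18 | 2,4,6-trimethoxyphenol | COc1cc(OC)c(O)c(OC)c1 | starting material
19 | 1-bromo-3-iodo-5-methoxybenzene | COc1cc(Br)cc(I)c1 | starting material
20 | 1-bromo-3-methoxy-5-(2,4,6-trimethoxyphenoxy)benzene | COc1cc(Br)cc(Oc2c(OC)cc(OC)cc2OC)c1 | intermediate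
21 | 1-[2-ethoxy-6-isopropoxy-4-methoxy-3-(2,4,6-trimethoxyphenyl)phenoxy]-3-methoxy-5-(2,4,6-trimethoxyphenoxy)benzene | COc1cc(Oc2c(OC)cc(OC)cc2OC)cc(Oc2c(OC(C)C)cc(OC)c(-c3c(OC)cc(OC)cc3OC)c2OCC)c1 | intermediate
22 | 3-[3-hydroxy-5-(2,4,6-trihydroxyphenoxy)phenoxy]biphenyl-2,2',4,4',6,6'-hexol | Oc1cc(Oc2c(O)cc(O)cc2O)cc(Oc2c(O)cc(O)c(-c3c(O)cc(O)cc3O)c2O)c1 | target

**Step count**
Total: 11 steps. Longest linear sequence: 9 steps (1, 2, 4, 5, 6, 7, 8, 10, 11) from compound 1; steps 3 and 9 are one-step side branches.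

**Steps most likely to fail**

Step 2. The two ortho-methoxy groups of the aryl ring may override the ynol ether polarisation and deliver tin to the aryl-bearing carbon, or the α-alkoxyvinylstannane may protodestannylate during purification. The fallback gives up the β-aryl α-alkoxyvinyl metal and carries ring D on the four-membered ring instead. It sets out from 1 and returns at 15.
- Iodine–lithium exchange on 1 (n-BuLi, THF, −78 °C) gives 2,4,6-trimethoxyphenyllithium F1.
- F1 adds to diethyl squarate to give 2,3-diethoxy-4-hydroxy-4-(2,4,6-trimethoxyphenyl)cyclobut-2-en-1-one F2.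
- Conc. HCl in CH2Cl2 converts F2 into 3-ethoxy-4-(2,4,6-trimethoxyphenyl)cyclobut-3-ene-1,2-dione F3.
- 1-Isopropoxyvinyllithium F4 (isopropyl vinyl ether, t-BuLi, THF, −78 → 0 °C) adds to the carbonyl next to the ethoxy-bearing carbon of F3 to give 3-ethoxy-4-hydroxy-4-(1-isopropoxyethenyl)-2-(2,4,6-trimethoxyphenyl)cyclobut-2-en-1-one F5.
- TBSOTf and 2,6-lutidine give 4-[(tert-butyldimethylsilyl)oxy]-3-ethoxy-4-(1-isopropoxyethenyl)-2-(2,4,6-trimethoxyphenyl)cyclobut-2-en-1-one F6.
- Thermolysis of F6 in toluene at 110 °C should give 15, now by closure onto an unsubstituted vinyl terminus (the C3–C4 bond of ring C).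

Step 6. Ring closure at the vinyl terminus that bears the di-ortho-substituted aryl group may be slow, so the monosubstituted ketene dimerises or is trapped, or the silyl group is lost and the hydroquinone oxidises. The fallback forms the ring C–ring D bond by cross-coupling of arenes and oxygenates afterwards. It sets out from 1 and returns at 22.
- Suzuki–Miyaura coupling of 1 with 2,4,6-trimethoxyphenylboronic acid (Pd(OAc)2, SPhos, K3PO4, toluene/H2O, 100 °C) gives 2,2',4,4',6,6'-hexamethoxybiphenyl F7.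
- n-BuLi (THF, 0 °C) metalates one of the four equivalent positions between two methoxy groups to give (2,2',4,4',6,6'-hexamethoxybiphenyl-3-yl)lithium F8.
- B(OMe)3 converts F8 into dimethyl (2,2',4,4',6,6'-hexamethoxybiphenyl-3-yl)boronate F9.
- H2O2/NaOH oxidises F9 to 2,2',4,4',6,6'-hexamethoxybiphenyl-3-ol F10.
- Ullmann coupling of F10 with 20 under the conditions of step 10 gives 2,2',4,4',6,6'-hexamethoxy-3-[3-methoxy-5-(2,4,6-trimethoxyphenoxy)phenoxy]biphenyl F11.
- BBr3 as in step 11 converts F11 into 22.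

Step 10. The copper phenoxide of the 2,6-dialkoxyphenol (one ortho group is isopropoxy) may fail to form the C–O bond, with reduction of the aryl bromide or oxidation of the phenol taking over. The fallback arylates the hindered phenol without metal, through trivalent iodine, and attaches ring A afterwards. It sets out from 19 and returns at 21.
- Oxidation of 19 with mCPBA and TsOH·H2O in MeCN, followed by 1,3,5-trimethoxybenzene, gives (3-bromo-5-methoxyphenyl)(2,4,6-trimethoxyphenyl)iodonium 4-methylbenzenesulfonate F12.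
- Phenol 17 with t-BuOK and F12 in THF at rt should receive the less electron-rich aryl group and give 1-bromo-3-[2-ethoxy-6-isopropoxy-4-methoxy-3-(2,4,6-trimethoxyphenyl)phenoxy]-5-methoxybenzene F13.
- Ullmann coupling of F13 with an excess of inexpensive 18 (CuI, picolinic acid, K3PO4, DMSO, 100 °C) gives 21.

Further compounds
F1 | step 2 | 2,4,6-trimethoxyphenyllithium | [Li]c1c(OC)cc(OC)cc1OC
F2 | step 2 | 2,3-diethoxy-4-hydroxy-4-(2,4,6-trimethoxyphenyl)cyclobut-2-en-1-one | CCOC1=C(OCC)C(O)(c2c(OC)cc(OC)cc2OC)C1=O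
F3 | step 2 | 3-ethoxy-4-(2,4,6-trimethoxyphenyl)cyclobut-3-ene-1,2-dione | CCOC1=C(c2c(OC)cc(OC)cc2OC)C(=O)C1=O
F4 | step 2 | 1-isopropoxyvinyllithium | [Li]C(=C)OC(C)C
F5 | step 2 | 3-ethoxy-4-hydroxy-4-(1-isopropoxyethenyl)-2-(2,4,6-trimethoxyphenyl)cyclobut-2-en-1-one | CCOC1=C(c2c(OC)cc(OC)cc2OC)C(=O)C1(O)C(=C)OC(C)C
F6 | step 2 | 4-[(tert-butyldimethylsilyl)oxy]-3-ethoxy-4-(1-isopropoxyethenyl)-2-(2,4,6-trimethoxyphenyl)cyclobut-2-en-1-one | CCOC1=C(c2c(OC)cc(OC)cc2OC)C(=O)C1(O[Si](C)(C)C(C)(C)C)C(=C)OC(C)C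
F7 | step 6 | 2,2',4,4',6,6'-hexamethoxybiphenyl | COc1cc(OC)c(-c2c(OC)cc(OC)cc2OC)c(OC)c1
F8 | step 6 | (2,2',4,4',6,6'-hexamethoxybiphenyl-3-yl)lithium | [Li]c1c(OC)cc(OC)c(-c2c(OC)cc(OC)cc2OC)c1OC
F9 | step 6 | dimethyl (2,2',4,4',6,6'-hexamethoxybiphenyl-3-yl)boronate | COB(OC)c1c(OC)cc(OC)c(-c2c(OC)cc(OC)cc2OC)c1OC
F10 | step 6 | 2,2',4,4',6,6'-hexamethoxybiphenyl-3-ol | Oc1c(OC)cc(OC)c(-c2c(OC)cc(OC)cc2OC)c1OC
F11 | step 6 | 2,2',4,4',6,6'-hexamethoxy-3-[3-methoxy-5-(2,4,6-trimethoxyphenoxy)phenoxy]biphenyl | COc1cc(Oc2c(OC)cc(OC)cc2OC)cc(Oc2c(OC)cc(OC)c(-c3c(OC)cc(OC)cc3OC)c2OC)c1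
F12 | step 10 | (3-bromo-5-methoxyphenyl)(2,4,6-trimethoxyphenyl)iodonium 4-methylbenzenesulfonate | COc1cc(Br)cc([I+]c2c(OC)cc(OC)cc2OC)c1.Cc1ccc(cc1)S(=O)(=O)[O-]
F13 | step 10 | 1-bromo-3-[2-ethoxy-6-isopropoxy-4-methoxy-3-(2,4,6-trimethoxyphenyl)phenoxy]-5-methoxybenzene | COc1cc(Br)cc(Oc2c(OC(C)C)cc(OC)c(-c3c(OC)cc(OC)cc3OC)c2OCC)c1
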